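**Plan**
- Target: 1-(3,4-dihydroxyphenyl)icosan-5-one, numbered from the benzylic carbon C1 to the methyl C20, ketone at C5. It has one ring (the catechol benzene) and no stereocenter.
- Enabling feature: a C1=C2 double bond would be conjugated to the catechol ring (a styrene), while C3 and C4 insulate C2 from the C5 carbonyl. The bond can therefore be cut as an alkene between a vinylarene and an unconjugated terminal alkene (a γ,δ-unsaturated ketone).
- Retrosynthetic cuts, in order: the two O–benzyl bonds together with the C1–C2 saturation; the C1=C2 alkene (cross-metathesis); the C4–C5 bond of the enone (acyl substitution); the exocyclic C=CH2 of the styrene (carbonyl olefination).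
- Forward: two parallel branches. The aryl aldehyde is methylenated to the styrene; hexadecanoyl chloride is converted to its Weinreb amide and then, with a butenyl Grignard reagent, to icos-1-en-5-one. Cross-metathesis joins the halves at C1=C2, and one hydrogenation saturates the alkene and frees the catechol.
- Stereochemistry: none to set. The E alkene from the key step is erased by hydrogenation.

Key step: step 4

Assumption: but-3-enylmagnesium bromide is used as its commercial THF solution, and the direct allylation of a methyl ketone enolate is avoided in favour of the Weinreb route because the regioisomeric and polyalkylated C20 ketones would be hard to separate.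

**Step 1**
Reactants: 1 3,4-bis(benzyloxy)benzaldehyde; 2 methyltriphenylphosphonium bromide
Product: 4 1,2-bis(benzyloxy)-4-ethenylbenzene, via methylenetriphenylphosphorane 3 (not isolated)
Conditions: 2 (1.3 equiv), KOtBu (1.25 equiv), THF, 0 °C, 30 min; then 1, 0 °C to rt; hexane trituration, short SiO2 plug; store cold and use promptly
Reagents that add atoms: none
Why: Wittig methylenation, in which the non-stabilised ylide 3 adds to the non-enolisable aryl aldehyde and the adduct collapses to the terminal alkene and triphenylphosphine oxide, conditions to which the benzyl ethers are inert and in which no stereochemical element arises.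

**Step 2**
Reactants: 5 hexadecanoyl chloride; 6 N,O-dimethylhydroxylamine hydrochloride
Product: 7 N-methoxy-N-methylhexadecanamide
Conditions: 6 (1.2 equiv), K2CO3 (2.5 equiv), EtOAc/H2O, 0 °C to rt
Reagents that add atoms: none
Why: Schotten–Baumann acylation (Weinreb amide formation), in which the amine liberated by carbonate attacks the acid chloride much faster than water does and the resulting amide is stable to the aqueous base.

**Step 3**
Reactants: 7 N-methoxy-N-methylhexadecanamide; 8 but-3-enylmagnesium bromide
Product: 10 icos-1-en-5-one, via chelated bromomagnesium hemiaminal 9 (not isolated)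
Conditions: 8 (1.5 equiv, THF solution), THF, 0 °C to rt; then 1 M HCl, 0 °C
Reagents that add atoms: none
Why: Weinreb ketone synthesis, in which a single addition gives the five-membered magnesium chelate 9 that holds the tetrahedral carbon until the acidic quench and so prevents a second addition, the terminal alkene of the reagent being a spectator.

**Step 4**
Reactants: 4 1,2-bis(benzyloxy)-4-ethenylbenzene; 10 icos-1-en-5-one
Product: 11 (E)-1-[3,4-bis(benzyloxy)phenyl]icos-1-en-5-one
Conditions: 4 (2.5 equiv), 10 (1 equiv), second-generation Grubbs catalyst RuCl2(CHPh)(PCy3)(H2IMes) (5 mol%, two portions), 1,4-benzoquinone (10 mol%), CH2Cl2 (0.1 M), 40 °C, argon sweep; then DMSO to scavenge ruthenium, SiO2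
Reagents that add atoms: none
Why: Olefin cross-metathesis: the benzylidene complex of divalent ruthenium loses PCy3, adds each terminal alkene by [2+2] cycloaddition to a ruthenacyclobutane and cycloreverts, so the alkylidene halves are exchanged and ethylene leaves the solution, which pulls the equilibrium toward the internal styrenyl alkene. The closest known reaction type is the ruthenium-catalysed cross-metathesis of styrenes lacking ortho substituents with unhindered terminal alkenes, which is established chemistry. No ring is closed and no stereocenter is formed; the only stereochemical element is the C1=C2 geometry, expected to be E under thermodynamic control through secondary metathesis and in any case removed in step 5. The step needs cross-coupling to prevail over homodimerisation: 4 is used in excess, the homodimer of 10 is an unhindered internal alkene that re-enters the cycle by secondary metathesis, and stilbene formation consumes only surplus 4. The C5 ketone, insulated from the alkene by C3 and C4, neither chelates nor deactivates the carbene, the benzyl ethers are inert, and 1,4-benzoquinone suppresses ruthenium hydride-mediated migration of the terminal double bond of 10, which would otherwise give chain-shortened homologues.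

**Step 5**
Reactants: 11 (E)-1-[3,4-bis(benzyloxy)phenyl]icos-1-en-5-one
Product: 13 1-(3,4-dihydroxyphenyl)icosan-5-one, via 1-[3,4-bis(benzyloxy)phenyl]icosan-5-one 12 (not isolated)
Conditions: H2 (1 atm), 10% Pd/C, EtOAc/EtOH (1:1), rt; filtration through Celite under argon
Reagents that add atoms: none
Why: Heterogeneous catalytic hydrogenation with hydrogenolysis, in which Pd/C first saturates the disubstituted styrenyl alkene to give 12 and then cleaves both benzylic C–O bonds as toluene, while the unactivated dialkyl ketone and the heteroatom-free benzylic C1 should be untouched at one atmosphere and room temperature.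

**Compound list**
1 | 3,4-bis(benzyloxy)benzaldehyde | O=Cc1ccc(OCc2ccccc2)c(OCc2ccccc2)c1 | starting material
2 | methyltriphenylphosphonium bromide | C[P+](c1ccccc1)(c1ccccc1)c1ccccc1.[Br-] | starting material
3 | methylenetriphenylphosphorane (not isolated) | C=P(c1ccccc1)(c1ccccc1)c1ccccc1 | intermediate
4 | 1,2-bis(benzyloxy)-4-ethenylbenzene | C=Cc1ccc(OCc2ccccc2)c(OCc2ccccc2)c1 | intermediate
5 | hexadecanoyl chloride | CCCCCCCCCCCCCCCC(=O)Cl | starting material
6 | N,O-dimethylhydroxylamine hydrochloride | CNOC.Cl | starting material
7 | N-methoxy-N-methylhexadecanamide | CCCCCCCCCCCCCCCC(=O)N(C)OC | intermediate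
8 | but-3-enylmagnesium bromide | C=CCC[Mg]Br | starting material
9 | chelated bromomagnesium hemiaminal, the tetrahedral adduct of 7 and 8 (racemic, not isolated) | CCCCCCCCCCCCCCCC(CCC=C)(O[Mg]Br)N(C)OC | intermediate
10 | icos-1-en-5-one | CCCCCCCCCCCCCCCC(=O)CCC=C | intermediate
11 | (E)-1-[3,4-bis(benzyloxy)phenyl]icos-1-en-5-one | CCCCCCCCCCCCCCCC(=O)CC/C=C/c1ccc(OCc2ccccc2)c(OCc2ccccc2)c1 | intermediate
12 | 1-[3,4-bis(benzyloxy)phenyl]icosan-5-one (not isolated) | CCCCCCCCCCCCCCCC(=O)CCCCc1ccc(OCc2ccccc2)c(OCc2ccccc2)c1 | intermediate
13 | 1-(3,4-dihydroxyphenyl)icosan-5-one | CCCCCCCCCCCCCCCC(=O)CCCCc1ccc(O)c(O)c1 | target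

**Step count**
Total: 5 steps. Longest linear sequence: 4 steps (5 → 7 → 10 → 11 → 13); the aryl branch (1 → 4) is one step and joins at step 4.

**Steps most likely to fail**

Step 4 (cross-metathesis). Homodimerisation of the electron-rich styrene could outrun cross-coupling, the catalyst could die before the aliphatic homodimer is recycled, or the terminal double bond of the enone could migrate before coupling and give inseparable lower homologues. The fallback forms the C1=C2 alkene by carbonyl olefination and sets out from aldehyde 1.
- A Wittig reaction of 1 with the ylide from commercial (3-carboxypropyl)triphenylphosphonium bromide (NaN(SiMe3)2, 2.2 equiv, THF, 0 °C to rt) should give 5-[3,4-bis(benzyloxy)phenyl]pent-4-enoic acid F1 as an E/Z mixture.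
- Activation with 1,1'-carbonyldiimidazole followed by amine salt 6 should give 5-[3,4-bis(benzyloxy)phenyl]-N-methoxy-N-methylpent-4-enamide F2.
- Pentadecylmagnesium bromide F3, made from 1-bromopentadecane and Mg in THF, should add once to F2 and after an HCl quench give 1-[3,4-bis(benzyloxy)phenyl]icos-1-en-5-one F4 as an E/Z mixture.
- Hydrogenation of F4 under the conditions of step 5 saturates both geometric isomers to the same compound, so the route is rejoined at saturated ketone 12 and continues to 13.

Step 5 (hydrogenation and double debenzylation). Hydrogenolysis could stall through poisoning of the palladium surface by ruthenium or phosphine residues from step 4, stop at partial debenzylation, or be followed by air oxidation of the catechol during filtration. The fallback separates the two events and removes the benzyl groups without hydrogen. It sets out from 11.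
- Homogeneous hydrogenation with H2 (1 atm) and RhCl(PPh3)3 (monovalent rhodium) in toluene/EtOH at rt should reduce only the alkene and give 12 as an isolated compound.
- BCl3 with pentamethylbenzene as cation scavenger in CH2Cl2 at −78 °C should then cleave both aryl benzyl ethers without touching the ketone, returning to the route at target 13.

Step 3 (Grignard addition to the Weinreb amide). Chelate 9 could collapse prematurely on warming and allow a second addition, or the basic reagent could deprotonate the amide alpha to the carbonyl and leave conversion incomplete. The fallback replaces polar addition by a catalytic acyl cross-coupling and sets out from acid chloride 5, bypassing amide 7.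
- But-3-enylzinc bromide F5 is prepared from 4-bromobut-1-ene, Zn dust and LiCl in THF.
- Coupling of F5 with 5 under Pd(PPh3)4 catalysis (zerovalent palladium, THF, rt; Negishi acylation) should give ketone 10 directly, where the route is rejoined. The organozinc reagent does not add to the product ketone.

**Further compounds**
F1 | step 4 | 5-[3,4-bis(benzyloxy)phenyl]pent-4-enoic acid (E/Z mixture) | OC(=O)CCC=Cc1ccc(OCc2ccccc2)c(OCc2ccccc2)c1
F2 | step 4 | 5-[3,4-bis(benzyloxy)phenyl]-N-methoxy-N-methylpent-4-enamide (E/Z mixture) | CON(C)C(=O)CCC=Cc1ccc(OCc2ccccc2)c(OCc2ccccc2)c1
F3 | step 4 | pentadecylmagnesium bromide | CCCCCCCCCCCCCCC[Mg]Br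
F4 | step 4 | 1-[3,4-bis(benzyloxy)phenyl]icos-1-en-5-one (E/Z mixture) | CCCCCCCCCCCCCCCC(=O)CCC=Cc1ccc(OCc2ccccc2)c(OCc2ccccc2)c1
F0 | step 5 | none | none
F5 | step 3 | but-3-enylzinc bromide | C=CCC[Zn]Br
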